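**Retrosynthetic overview**

- The target goes back to the C2=C3/C7=C14 diene 20 (bromohydrin across C2=C3) and from there to the 10R alcohol 19 (bromide by inversion at C10).
- The strategy rests on ring B (C6–C1–C2–C3–C4–C5): the methyl-bearing C3 (with C15) lies between C2 and C4. Ring B is therefore first the spiro cyclopentanone 12 (C6–C1–C2(=O)–C4–C5), and diazoethane inserts the CH(CH3) unit (bonds C2–C3 and C3–C4).
- The five-membered ring B comes from the ring-A aldehyde 6: allylation of its dienolate at C6, Wacker oxidation, aldol closure and conjugate reduction.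
- Ring A comes from geranyl acetate by Shi epoxidation and titanium(III) radical cyclisation (C11–C6 bond), which fixes C10 and leaves the C7=C14 methylene.
- Ring order: A, then B as a cyclopentanone, then B enlarged to six members; the C2=C3 alkene, the C10 bromide and the bromohydrin follow.

Key step: step 11

Remark: atom numbers are those of the chamigrane skeleton (C6 spiro; ring B C1–C5; ring A C7–C11 with C12/C13 on C11; C14 exocyclic CH2; C15 on C3). Ketone 15 is carried on as its C3 epimer mixture, since C3 becomes sp2 in step 12.

**Route**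

Step 1
Reactants: 1 geranyl acetate
Product: 2 (6R)-6,7-epoxygeranyl acetate
Conditions: D-fructose-derived Shi ketone (cat.), Oxone, K2CO3, Bu4NHSO4, MeCN/DMM–aq. Na2B4O7/EDTA, 0 °C
Reagents that add atoms: potassium peroxymonosulfate (Oxone), OOS(=O)(=O)[O-].[K+]
Why: Shi asymmetric epoxidation, in which the chiral dioxirane attacks the electron-rich distal trisubstituted alkene in preference to the acetate-deactivated 2,3-alkene through the spiro transition state and sets the future C10 as R.

Step 2
Reactants: 2 (6R)-6,7-epoxygeranyl acetate
Product: 3 [(1S,3R)-3-hydroxy-2,2-dimethyl-6-methylidenecyclohexyl]methyl acetate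
Conditions: Cp2TiCl2 (2.2 equiv), Mn dust, THF, rt; then dil. aq. HCl
Reagents that add atoms: none
Why: Titanocene(III)-mediated radical epoxypolyene cyclisation, in which single-electron opening of the epoxide gives the tertiary C11 radical, ring A closes by 6-endo-trig attack on the alkene (C11–C6 bond) through a chair with the C10–O–Ti and CH2OAc groups equatorial (10R kept, C6 set cis to it), and the C7 radical is trapped by a second Ti(III) and loses a hydrogen from C14 to give the exocyclic alkene.

Step 3
Reactants: 3 [(1S,3R)-3-hydroxy-2,2-dimethyl-6-methylidenecyclohexyl]methyl acetate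
Product: 4 [(1S,3R)-3-(tert-butyldimethylsilyloxy)-2,2-dimethyl-6-methylidenecyclohexyl]methyl acetate
Conditions: TBSOTf, 2,6-lutidine, CH2Cl2, 0 °C
Reagents that add atoms: tert-butyldimethylsilyl triflate, CC(C)(C)[Si](C)(C)OS(=O)(=O)C(F)(F)F
Why: Silylation of the hindered secondary alcohol next to the gem-dimethyl carbon needs the silyl triflate, and the resulting ether should survive every step up to step 14.

Step 4
Reactants: 4 [(1S,3R)-3-(tert-butyldimethylsilyloxy)-2,2-dimethyl-6-methylidenecyclohexyl]methyl acetate
Product: 5 [(1S,3R)-3-(tert-butyldimethylsilyloxy)-2,2-dimethyl-6-methylidenecyclohexyl]methanol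
Conditions: K2CO3 (cat.), MeOH, rt
Reagents that add atoms: none
Why: Base-catalysed transesterification removes the primary acetate and leaves the silyl ether and the alkene untouched.

Step 5
Reactants: 5 [(1S,3R)-3-(tert-butyldimethylsilyloxy)-2,2-dimethyl-6-methylidenecyclohexyl]methanol
Product: 6 (1S,3R)-3-(tert-butyldimethylsilyloxy)-2,2-dimethyl-6-methylidenecyclohexane-1-carbaldehyde
Conditions: Dess–Martin periodinane, CH2Cl2, rt
Reagents that add atoms: none
Why: Dess–Martin oxidation gives the β,γ-unsaturated aldehyde under near-neutral conditions, and any epimerisation at C6 or drift into conjugation is harmless because C6 becomes sp2 in step 6.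

Step 6
Reactants: 6 (1S,3R)-3-(tert-butyldimethylsilyloxy)-2,2-dimethyl-6-methylidenecyclohexane-1-carbaldehyde; 7 allyl bromide
Product: 9 (1S,3R)-1-allyl-3-(tert-butyldimethylsilyloxy)-2,2-dimethyl-6-methylidenecyclohexane-1-carbaldehyde, via potassium dienolate 8 (not isolated)
Conditions: KOt-Bu, THF, 0 °C; allyl bromide, 0 °C → rt
Reagents that add atoms: allyl bromide (7), C=CCBr
Why: α-Alkylation of an extended enolate at C6 (any O-allyl dienol ether converges on 9 by Claisen rearrangement), in which the allyl group enters anti to the pseudoaxial C11 methyl of the conformer with equatorial OTBS, the other face being shielded by that methyl or, after ring inversion, by the axial silyloxy group, so that C1 ends trans to the C10 oxygen.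

Step 7
Reactants: 9 (1S,3R)-1-allyl-3-(tert-butyldimethylsilyloxy)-2,2-dimethyl-6-methylidenecyclohexane-1-carbaldehyde
Product: 10 (1S,3R)-3-(tert-butyldimethylsilyloxy)-2,2-dimethyl-6-methylidene-1-(2-oxopropyl)cyclohexane-1-carbaldehyde
Conditions: PdCl2 (cat.), CuCl, O2 (1 atm), DMF/H2O, rt
Reagents that add atoms: water, O
Why: Tsuji–Wacker oxidation converts the monosubstituted allyl alkene into the methyl ketone with Markovnikov selectivity, while the 1,1-disubstituted C7=C14 alkene next to the quaternary C6 is much slower to react.

Step 8
Reactants: 10 (1S,3R)-3-(tert-butyldimethylsilyloxy)-2,2-dimethyl-6-methylidene-1-(2-oxopropyl)cyclohexane-1-carbaldehyde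
Product: 11 (6S,10R)-10-(tert-butyldimethylsilyloxy)-11,11-dimethyl-7-methylidene spiro cyclopentenone with ring B = C6–C1H2–C2(=O)–C4H=C5H
Conditions: KOH, MeOH/THF, rt → 50 °C
Reagents that add atoms: none
Why: Intramolecular aldol condensation, in which the aldehyde cannot enolise and only the methyl enolate of the ketone can reach it, so the 4,4-disubstituted cyclopentenone is the single productive closure (C4–C5 bond).

Step 9
Reactants: 11 spiro cyclopentenone
Product: 12 (6R,10R)-10-(tert-butyldimethylsilyloxy)-11,11-dimethyl-7-methylidenespiro[4.5]decan-2-one with ring B = C6–C1H2–C2(=O)–C4H2–C5H2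
Conditions: [(Ph3P)CuH]6 (Stryker's reagent), wet benzene, rt
Reagents that add atoms: none
Why: Copper hydride conjugate reduction delivers hydride to C5 of the enone only and does not touch the isolated exocyclic alkene, which hydrogenation over a metal catalyst would.

Step 10
Reactants: 13 N-ethyl-N-nitrosourea
Product: 14 diazoethane (ethereal solution, dried over KOH and used at once)
Conditions: 40% aq. KOH, Et2O, 0 °C
Reagents that add atoms: none
Why: Base-induced cleavage of an N-alkyl-N-nitrosourea is the standard source of an alcohol-free diazoalkane solution.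

Step 11
Reactants: 12 spiro[4.5]decan-2-one; 14 diazoethane
Product: 15 (3R,6R,10R)-10-(tert-butyldimethylsilyloxy)chamigr-7(14)-en-2-one (3-methyl-2-ketone; formed and used as the C3 epimer mixture, equatorial-methyl epimer shown)
Conditions: BF3·OEt2, CH3CHN2 (slight excess, Et2O), CH2Cl2, −78 °C
Reagents that add atoms: diazoethane (14), CC=[N+]=[N-]
Why: BF3 activates the C2 carbonyl, the diazo carbon adds to C2 to give a β-oxido alkyldiazonium betaine, and C4 shifts from C2 to that carbon as N2 leaves, so that C3 with C15 is bonded to C2 by the addition and to C4 by the shift. The closest known reaction type is the Lewis-acid-promoted diazoalkane homologation of cycloalkanones (Tiffeneau–Demjanov-type 1,2-shift). No ring is closed from a chain: ring B grows from five to six members by ring expansion through the 1,2-alkyl shift, with the ketone staying at C2. The new stereocentre C3 is not usefully controlled (it follows the face of addition and the betaine conformation), but it is α to the ketone, can equilibrate to the equatorial methyl epimer and becomes sp2 in step 12. The step needs migration of C4 instead of C1 and a single insertion: C1 is neopentylic next to the quaternary C6, so the betaine conformer with C1 anti-periplanar to the leaving N2 is compressed and C4 should shift. The α-methyl group of 15, the low temperature and the limited diazoethane should hold back a second homologation and epoxide formation.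

Step 12
Reactants: 15 3-methyl-2-ketone
Product: 17 (6R,10R)-10-(tert-butyldimethylsilyloxy)chamigra-2,7(14)-dien-2-yl trifluoromethanesulfonate, via lithium enolate 16 (not isolated)
Conditions: LiHMDS (0.95 equiv), THF, 0 °C → rt (equilibration); PhNTf2, −78 °C → rt
Reagents that add atoms: N-phenylbis(trifluoromethanesulfonimide), O=S(=O)(N(c1ccccc1)S(=O)(=O)C(F)(F)F)C(F)(F)F
Why: Enolate triflation under equilibrating conditions (slight excess of ketone) should give the more substituted C2=C3 enolate, which is favoured over the C1=C2 enolate next to the quaternary C6, and O-sulfonylation fixes that regiochemistry.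

Step 13
Reactants: 17 enol triflate
Product: 18 (6R,10R)-10-(tert-butyldimethylsilyloxy)chamigra-2,7(14)-diene
Conditions: Pd(OAc)2 (cat.), PPh3, Bu3N, HCO2H, DMF, 60 °C
Reagents that add atoms: none
Why: Palladium-catalysed formate reduction of an enol triflate (oxidative addition, formate exchange, decarboxylation, reductive elimination) replaces OTf by H without moving the C2=C3 double bond.

Step 14
Reactants: 18 diene silyl ether
Product: 19 (6R,10R)-chamigra-2,7(14)-dien-10-ol
Conditions: TBAF, THF, 50 °C
Reagents that add atoms: none
Why: Fluoride-induced desilylation frees the hindered C10 alcohol, and nothing else in the molecule responds to fluoride.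

Step 15
Reactants: 19 (6R,10R)-chamigra-2,7(14)-dien-10-ol
Product: 20 (6R,10S)-10-bromochamigra-2,7(14)-diene
Conditions: CBr4, PPh3, CH2Cl2, 0 °C → reflux
Reagents that add atoms: carbon tetrabromide, BrC(Br)(Br)Br
Why: Appel reaction, in which the alkoxyphosphonium ion is displaced by bromide in an SN2 step with inversion (10R → 10S) through the ring-A chair that holds the leaving group axial, so that bromide enters along the open equatorial path, as in inversions of axial 3-hydroxy-4,4-dimethyl terpenoid alcohols.

Step 16
Reactants: 20 (6R,10S)-10-bromochamigra-2,7(14)-diene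
Product: 21 (2R,3R,6R,10S)-2,10-dibromochamigr-7(14)-en-3-ol
Conditions: NBS (1.0 equiv), acetone/H2O, 0 °C, dark
Reagents that add atoms: N-bromosuccinimide, O=C1CCC(=O)N1Br; water, O
Why: Bromohydrin formation, in which Br+ should add to the more nucleophilic trisubstituted C2=C3 alkene on the face anti to the pseudoaxial C7 (the C11 side) and water should open the unsymmetrical bromonium ion at tertiary C3 from the opposite face (Markovnikov, anti), giving 2R-Br and 3R-OH trans and diequatorial after ring-B relaxation, while the hindered 1,1-disubstituted C7=C14 alkene should react more slowly.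

**Compound list**

1 | geranyl acetate | CC(C)=CCC/C(C)=C/COC(C)=O | starting material
2 | (6R)-6,7-epoxygeranyl acetate | CC(=O)OC/C=C(\C)CC[C@H]1OC1(C)C | intermediate
3 | [(1S,3R)-3-hydroxy-2,2-dimethyl-6-methylidenecyclohexyl]methyl acetate | C=C1CC[C@@H](O)C(C)(C)[C@H]1COC(C)=O | intermediate
4 | [(1S,3R)-3-(tert-butyldimethylsilyloxy)-2,2-dimethyl-6-methylidenecyclohexyl]methyl acetate | C=C1CC[C@@H](O[Si](C)(C)C(C)(C)C)C(C)(C)[C@H]1COC(C)=O | intermediate
5 | [(1S,3R)-3-(tert-butyldimethylsilyloxy)-2,2-dimethyl-6-methylidenecyclohexyl]methanol | C=C1CC[C@@H](O[Si](C)(C)C(C)(C)C)C(C)(C)[C@H]1CO | intermediate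
6 | (1S,3R)-3-(tert-butyldimethylsilyloxy)-2,2-dimethyl-6-methylidenecyclohexane-1-carbaldehyde | C=C1CC[C@@H](O[Si](C)(C)C(C)(C)C)C(C)(C)[C@H]1C=O | intermediate
7 | allyl bromide | C=CCBr | starting material
8 | potassium dienolate of aldehyde 6 | C=C1CC[C@@H](O[Si](C)(C)C(C)(C)C)C(C)(C)C1=C[O-].[K+] | intermediate
9 | (1S,3R)-1-allyl-3-(tert-butyldimethylsilyloxy)-2,2-dimethyl-6-methylidenecyclohexane-1-carbaldehyde | C=C1CC[C@@H](O[Si](C)(C)C(C)(C)C)C(C)(C)[C@@]1(CC=C)C=O | intermediate
10 | (1S,3R)-3-(tert-butyldimethylsilyloxy)-2,2-dimethyl-6-methylidene-1-(2-oxopropyl)cyclohexane-1-carbaldehyde | C=C1CC[C@@H](O[Si](C)(C)C(C)(C)C)C(C)(C)[C@@]1(CC(C)=O)C=O | intermediate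
11 | (6S,10R) spiro cyclopentenone, ring B C6–C1H2–C2(=O)–C4H=C5H | C=C1CC[C@@H](O[Si](C)(C)C(C)(C)C)C(C)(C)[C@@]12C=CC(=O)C2 | intermediate
12 | (6R,10R)-10-(tert-butyldimethylsilyloxy)-11,11-dimethyl-7-methylidenespiro[4.5]decan-2-one (key-step precursor) | C=C1CC[C@@H](O[Si](C)(C)C(C)(C)C)C(C)(C)[C@@]12CCC(=O)C2 | intermediate
13 | N-ethyl-N-nitrosourea | CCN(N=O)C(N)=O | starting material
14 | diazoethane | CC=[N+]=[N-] | intermediate
15 | (3R,6R,10R)-10-(tert-butyldimethylsilyloxy)chamigr-7(14)-en-2-one (C3 epimer mixture, 3R shown) | C=C1CC[C@@H](O[Si](C)(C)C(C)(C)C)C(C)(C)[C@@]12CC[C@@H](C)C(=O)C2 | intermediate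
16 | lithium C2=C3 enolate of 15 | C=C1CC[C@@H](O[Si](C)(C)C(C)(C)C)C(C)(C)[C@@]12CCC(C)=C([O-])C2.[Li+] | intermediate
17 | (6R,10R)-10-(tert-butyldimethylsilyloxy)chamigra-2,7(14)-dien-2-yl trifluoromethanesulfonate | C=C1CC[C@@H](O[Si](C)(C)C(C)(C)C)C(C)(C)[C@@]12CCC(C)=C(OS(=O)(=O)C(F)(F)F)C2 | intermediate
18 | (6R,10R)-10-(tert-butyldimethylsilyloxy)chamigra-2,7(14)-diene | C=C1CC[C@@H](O[Si](C)(C)C(C)(C)C)C(C)(C)[C@@]12CCC(C)=CC2 | intermediate
19 | (6R,10R)-chamigra-2,7(14)-dien-10-ol | C=C1CC[C@@H](O)C(C)(C)[C@@]12CCC(C)=CC2 | intermediate
20 | (6R,10S)-10-bromochamigra-2,7(14)-diene | C=C1CC[C@H](Br)C(C)(C)[C@@]12CCC(C)=CC2 | intermediate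
21 | (2R,3R,6R,10S)-2,10-dibromochamigr-7(14)-en-3-ol | C=C1CC[C@H](Br)C(C)(C)[C@@]12CC[C@@](C)(O)[C@H](Br)C2 | target

**Step count**

Total: 16 steps. Longest linear sequence: 15 steps (steps 1–9 and 11–16, from 1 to 21); step 10 is a one-step side branch.

**Steps most likely to fail**

1. Step 15 (inversion at C10). The oxyphosphonium group sits equatorial in the favoured ring-A chair, anti-periplanar to the C11–C6 bond. Ionisation with a Wagner–Meerwein shift (ring contraction) or E2 loss toward C9 may therefore outrun the SN2 attack, which has to pass through the less populated chair with an axial leaving group. Fallback: activation and displacement are separated. From 19, the C10 trifluoromethanesulfonate F1 is prepared (Tf2O, pyridine, CH2Cl2, −30 °C). It is then displaced by tetrabutylammonium bromide in toluene at rt, that is, by a non-basic bromide in a non-ionising medium with no phosphorus species present. This returns to the route at 20.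

2. Step 16 (bromohydrin). The water capture needed at C3 is Markovnikov but not trans-diaxial in the favoured ring-B conformer. Bromonium formation on the C7 face followed by diaxial opening, opening at C2, attack on the C7=C14 alkene, or transannular capture by it may therefore compete and erode the face and site selectivity. Fallback: the C2 configuration is fixed before oxygen is introduced. From 20, pyridinium tribromide (1 equiv, CH2Cl2, −40 °C) adds bromine across C2=C3. The trans-diequatorial tribromide F2 is the one wanted. Any trans-diaxial isomer, the (2S,3S)-tribromide F3, from attack on the other face should be enriched in F2 by thermal 1,2-dibromide interchange in a polar solvent. Silver nitrate in aqueous acetone then ionises the tertiary C3–Br bond with participation of the C2 bromine, and water enters at C3 with retention. This returns to the route at 21.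

3. Step 11 (ring expansion). Migration of C1 instead of C4, a second insertion into 15, or collapse of the betaine to an epoxide may lower the yield of the wanted ketone. Fallback: regiochemistry is set by enolisation instead of by migratory preference. From 12, kinetic deprotonation on the unhindered C4 side and silylation (LDA, THF, −78 °C; TMSCl) give the C2=C4 trimethylsilyl enol ether F4. Zinc-carbenoid cyclopropanation with 1,1-diiodoethane and diethylzinc gives the methyl-substituted siloxycyclopropane F5. Iron(III) chloride in DMF cleaves the C2–C4 bond to the ring-enlarged 4-chloro-3-methyl-2-ketone F6 (Saegusa–Ito-type ring expansion). Sodium acetate in methanol eliminates HCl to the 3-methyl-3-en-2-one F7. Conjugate reduction with Stryker's reagent returns to the route at 15.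

**Further compounds**

F1 | step 15 | (6R,10R)-chamigra-2,7(14)-dien-10-yl trifluoromethanesulfonate | C=C1CC[C@@H](OS(=O)(=O)C(F)(F)F)C(C)(C)[C@@]12CCC(C)=CC2
F2 | step 16 | (2R,3R,6R,10S)-2,3,10-tribromochamigr-7(14)-ene | C=C1CC[C@H](Br)C(C)(C)[C@@]12CC[C@@](C)(Br)[C@H](Br)C2
F3 | step 16 | (2S,3S,6R,10S)-2,3,10-tribromochamigr-7(14)-ene | C=C1CC[C@H](Br)C(C)(C)[C@@]12CC[C@](C)(Br)[C@@H](Br)C2
F4 | step 11 | C2=C4 trimethylsilyl enol ether of 12 | C=C1CC[C@@H](O[Si](C)(C)C(C)(C)C)C(C)(C)[C@@]12CC=C(O[Si](C)(C)C)C2
F5 | step 11 | methyl-substituted siloxycyclopropane (C3 bridging C2 and C4) | C=C1CC[C@@H](O[Si](C)(C)C(C)(C)C)C(C)(C)[C@@]12CC3C(C)C3(O[Si](C)(C)C)C2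
F6 | step 11 | 4-chloro-3-methyl-2-ketone | C=C1CC[C@@H](O[Si](C)(C)C(C)(C)C)C(C)(C)[C@@]12CC(Cl)C(C)C(=O)C2
F7 | step 11 | 3-methyl-3-en-2-one | C=C1CC[C@@H](O[Si](C)(C)C(C)(C)C)C(C)(C)[C@@]12CC=C(C)C(=O)C2
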